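**Retrosynthetic overview**

- The strategy rests on the 1,2-dioxolane O1–O2–C3–C4–C5: C3 (methyl, CH2CO2H) and C5 (methyl, chain CH2) are both quaternary peroxide carbons joined through the lone ring methylene C4, so C5 can be the carbonyl carbon of a methyl ketone and C4–C3 the two carbons of a 2-methyl-1-alkene.
- Key disconnection: C4–C5 and C3–O2, giving the triethylsilylperoxy ketal 19 of ketone 15 and the silyl ether 21 of 3-methylbut-3-en-1-ol; the acid is revealed afterwards by desilylation and oxidation of the two-carbon arm.
- Ketone 15 comes from enone 13 by a catalyst-controlled methyl conjugate addition, 13 from aldehyde 11 and an acetonyl ylide, and 11 from (R)-citronellol 3 and the ylide of phosphonium salt 2 by Wittig coupling and hydrogenation.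
- Ring order: the benzene ring is bought; the dioxolane, the only ring made, is closed in step 14, two steps before the end.

Key step: step 14

Assumption: the Josiphos enantiomer named in step 9 is taken to direct methyl to the Si face of C4 of enone 13; the sense would be checked on a small scale and the mirror-image ligand used if it proves opposite.

**Route**

Step 1
Reactants: 1 (5-bromopentyl)benzene
Product: 2 triphenyl(5-phenylpentyl)phosphonium bromide
Conditions: PPh3, MeCN, reflux
Reagents that add atoms: triphenylphosphine, c1ccc(cc1)P(c1ccccc1)c1ccccc1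
Why: SN2 quaternisation of triphenylphosphine by the unhindered primary bromide should give the phosphonium salt.

Step 2
Reactants: 3 (R)-citronellol
Product: 4 (R)-tert-butyl[(3,7-dimethyloct-6-en-1-yl)oxy]dimethylsilane
Conditions: TBSCl, imidazole, CH2Cl2, 0 °C to rt
Reagents that add atoms: tert-butyldimethylsilyl chloride, CC(C)(C)[Si](C)(C)Cl
Why: Imidazole-promoted O-silylation of the primary alcohol masks the hydroxyl for the ozonolysis and ylide steps and leaves the purchased R stereocentre untouched.

Step 3
Reactants: 4 (R)-tert-butyl[(3,7-dimethyloct-6-en-1-yl)oxy]dimethylsilane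
Product: 6 (R)-6-[(tert-butyldimethylsilyl)oxy]-4-methylhexanal, via ozonide 5 (not isolated)
Conditions: O3, CH2Cl2, −78 °C; then PPh3, −78 °C to rt
Reagents that add atoms: ozone, [O-][O+]=O
Why: Ozonolysis of the trisubstituted alkene with reductive cleavage of the ozonide by PPh3 should give the aldehyde and acetone, leaving the silyl ether and the stereocentre (γ to the new carbonyl) unchanged.

Step 4
Reactants: 2 triphenyl(5-phenylpentyl)phosphonium bromide; 6 (R)-6-[(tert-butyldimethylsilyl)oxy]-4-methylhexanal
Product: 8 (R,Z)-tert-butyldimethyl[(3-methyl-11-phenylundec-6-en-1-yl)oxy]silane, via ylide 7 (not isolated)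
Conditions: NaN(SiMe3)2, THF, 0 °C; then 6, −78 °C to rt
Reagents that add atoms: none
Why: Wittig olefination with the non-stabilised ylide under lithium-free conditions joins the two fragments at C6=C7; the expected Z geometry does not matter because the alkene is saturated next.

Step 5
Reactants: 8 (R,Z)-tert-butyldimethyl[(3-methyl-11-phenylundec-6-en-1-yl)oxy]silane
Product: 9 (R)-tert-butyldimethyl[(3-methyl-11-phenylundecyl)oxy]silane
Conditions: H2 (1 atm), 10% Pd/C, EtOAc, rt
Reagents that add atoms: none
Why: Heterogeneous catalytic hydrogenation of the disubstituted alkene at atmospheric pressure in a non-protic solvent should leave the benzene ring and the silyl ether intact.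

Step 6
Reactants: 9 (R)-tert-butyldimethyl[(3-methyl-11-phenylundecyl)oxy]silane
Product: 10 (R)-3-methyl-11-phenylundecan-1-ol
Conditions: camphorsulfonic acid (cat.), MeOH/CH2Cl2, 0 °C to rt
Reagents that add atoms: none
Why: Acid-catalysed methanolysis of the primary TBS ether transfers the silyl group to methanol and frees the alcohol; nothing else in the molecule is acid-sensitive.

Step 7
Reactants: 10 (R)-3-methyl-11-phenylundecan-1-ol
Product: 11 (R)-3-methyl-11-phenylundecanal
Conditions: TEMPO (cat.), PhI(OAc)2, CH2Cl2, rt
Reagents that add atoms: none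
Why: TEMPO-catalysed oxidation with PhI(OAc)2 as terminal oxidant stops at the aldehyde in the absence of water, and the β stereocentre cannot epimerise.

Step 8
Reactants: 11 (R)-3-methyl-11-phenylundecanal; 12 1-(triphenylphosphoranylidene)propan-2-one
Product: 13 (R,E)-6-methyl-14-phenyltetradec-3-en-2-one
Conditions: toluene, 90 °C
Reagents that add atoms: none
Why: Wittig olefination with the carbonyl-stabilised acetonyl ylide should give the E-enone, as is usual with unhindered aliphatic aldehydes.

Step 9
Reactants: 13 (R,E)-6-methyl-14-phenyltetradec-3-en-2-one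
Product: 15 (4S,6R)-4,6-dimethyl-14-phenyltetradecan-2-one, via magnesium enolate 14 (not isolated)
Conditions: MeMgBr (slow addition), CuBr·SMe2 (5 mol%), (S)-1-[(Rp)-2-(diphenylphosphino)ferrocenyl]ethyldicyclohexylphosphine (Josiphos, 6 mol%), t-BuOMe, −75 °C; then aq NH4Cl
Reagents that add atoms: methylmagnesium bromide, C[Mg]Br
Why: Copper-catalysed asymmetric conjugate addition of a Grignard reagent to an acyclic enone with a Josiphos-type ferrocenyl diphosphine should deliver methyl to the Si face of C4 under catalyst control, setting the 4S centre (1,3-anti to the remote C6 methyl), while low temperature and slow addition suppress 1,2-addition.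

Step 10
Reactants: 15 (4S,6R)-4,6-dimethyl-14-phenyltetradecan-2-one
Product: 16 (4S,6R)-2,4,6-trimethyl-14-phenyltetradec-1-ene
Conditions: Ph3PCH3Br, KOtBu, THF, 0 °C to rt
Reagents that add atoms: methyltriphenylphosphonium bromide, [Br-].C[P+](c1ccccc1)(c1ccccc1)c1ccccc1
Why: Wittig methylenation of the methyl ketone gives the 2-methyl-1-alkene from which the mixed peroxy ketal can be made cleanly, and C4, being β to the carbonyl, cannot epimerise under the basic ylide.

Step 11
Reactants: 16 (4S,6R)-2,4,6-trimethyl-14-phenyltetradec-1-ene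
Product: 18 (4S,6R)-2-hydroperoxy-2-methoxy-4,6-dimethyl-14-phenyltetradecane (both C2 epimers), via carbonyl oxide 17 (not isolated)
Conditions: O3 (limiting, Sudan Red 7B indicator), CH2Cl2/MeOH, −78 °C; N2 purge, no reductant
Reagents that add atoms: ozone, [O-][O+]=O; methanol, CO
Why: Ozonolysis in methanol (Criegee cleavage with solvent capture) should split the 1,1-disubstituted alkene into formaldehyde and the more substituted carbonyl oxide 17, which methanol traps as the α-methoxy hydroperoxide with exactly one OOH and one OMe on the former ketone carbon; the alkene is far more reactive towards ozone than the monoalkylbenzene.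

Step 12
Reactants: 18 (4S,6R)-2-hydroperoxy-2-methoxy-4,6-dimethyl-14-phenyltetradecane (both C2 epimers)
Product: 19 triethyl{[(4S,6R)-2-methoxy-4,6-dimethyl-14-phenyltetradecan-2-yl]peroxy}silane (both C2 epimers)
Conditions: Et3SiCl, imidazole, DMF, 0 °C
Reagents that add atoms: chlorotriethylsilane, CC[Si](Cl)(CC)CC
Why: O-Silylation of the hydroperoxide gives the triethylsilylperoxy ketal, in which the peroxide tolerates the Lewis acid yet can still close the ring with loss of silicon; the C2 epimers converge in the next step.

Step 13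
Reactants: 20 3-methylbut-3-en-1-ol
Product: 21 tert-butyl[(3-methylbut-3-en-1-yl)oxy]diphenylsilane
Conditions: TBDPSCl, imidazole, CH2Cl2, rt
Reagents that add atoms: tert-butyl(chloro)diphenylsilane, CC(C)(C)[Si](Cl)(c1ccccc1)c1ccccc1
Why: O-Silylation with the bulky, Lewis acid-tolerant TBDPS group keeps the hydroxyl from trapping the cationic intermediates of the annulation.

Step 14
Reactants: 19 triethyl{[(4S,6R)-2-methoxy-4,6-dimethyl-14-phenyltetradecan-2-yl]peroxy}silane (both C2 epimers); 21 tert-butyl[(3-methylbut-3-en-1-yl)oxy]diphenylsilane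
Product: 24 tert-butyl{2-[(3S,5R)-5-[(2S,4R)-2,4-dimethyl-12-phenyldodecyl]-3,5-dimethyl-1,2-dioxolan-3-yl]ethoxy}diphenylsilane, via peroxycarbenium ion 22 (not isolated), via tertiary carbocation 23 (not isolated)
Conditions: SnCl4 (1 equiv), 21 (3 equiv), CH2Cl2, −78 °C; aq NaHCO3; SiO2 chromatography, then preparative HPLC
Reagents that add atoms: none
Why: SnCl4 ionises the methoxy group of 19 to peroxycarbenium ion 22, whose carbon is attacked by the unsubstituted CH2 terminus of alkene 21 to form C4–C5 and tertiary cation 23; the silyl-bearing peroxy oxygen then captures that cation and chloride removes Et3Si, forming O2–C3. The closest known reaction type is the Lewis acid-mediated annulation of triethylsilylperoxy ketals with alkenes to 1,2-dioxolanes, established for ketone-derived ions and 1,1-disubstituted alkenes. The dioxolane closes stepwise in a (3+2) sense, the ring-forming event being a five-membered collapse of oxygen onto a cation through an envelope transition state. C5 and C3 are both created here: their relative configuration is set in that envelope, which is least strained with the two methyl groups in the syn pseudoaxial sites and the two CH2 arms pseudoequatorial (cis-dimethyl, as required), whereas the face of 22 that is attacked is not steered by the acyclic chain centres, so the sense at C5 is fixed only by separation. The step needs Markovnikov C-attack and O-closure in preference to proton loss: the 1,1-disubstituted alkene supplies a tertiary cation, the silyl ether oxygen of the arm could only close an oxetane, and −78 °C disfavours elimination. Chromatography and preparative HPLC should remove the two trans-dimethyl isomers and the cis isomer of opposite ring configuration, leaving 24, which has no hydrogen on either peroxy carbon and so tolerates the remaining steps.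

Step 15
Reactants: 24 tert-butyl{2-[(3S,5R)-5-[(2S,4R)-2,4-dimethyl-12-phenyldodecyl]-3,5-dimethyl-1,2-dioxolan-3-yl]ethoxy}diphenylsilane
Product: 25 2-[(3S,5R)-5-[(2S,4R)-2,4-dimethyl-12-phenyldodecyl]-3,5-dimethyl-1,2-dioxolan-3-yl]ethan-1-ol
Conditions: Bu4NF, AcOH, THF, 0 °C to rt
Reagents that add atoms: none
Why: Fluoride-mediated desilylation buffered with acetic acid removes the TBDPS group, and the peroxide, lacking hydrogen on both peroxy carbons, cannot undergo base-induced Kornblum–DeLaMare fragmentation.

Step 16
Reactants: 25 2-[(3S,5R)-5-[(2S,4R)-2,4-dimethyl-12-phenyldodecyl]-3,5-dimethyl-1,2-dioxolan-3-yl]ethan-1-ol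
Product: 27 2-[(3R,5R)-5-[(2S,4R)-2,4-dimethyl-12-phenyldodecyl]-3,5-dimethyl-1,2-dioxolan-3-yl]acetic acid (CNP0188135.5), via aldehyde 26 (not isolated)
Conditions: TEMPO (cat.), PhI(OAc)2 (2.2 equiv), MeCN/CH2Cl2/H2O, rt
Reagents that add atoms: water, O
Why: The aqueous TEMPO/PhI(OAc)2 oxidation takes the primary alcohol through aldehyde 26 to the carboxylic acid under near-neutral, metal-free conditions with no reductant or strong base to cleave the O–O bond; the C3 descriptor changes from S to R only because the CIP rank of the side arm rises.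

**Compound list**

1 | (5-bromopentyl)benzene | BrCCCCCc1ccccc1 | starting material
2 | triphenyl(5-phenylpentyl)phosphonium bromide | [Br-].c1ccccc1CCCCC[P+](c1ccccc1)(c1ccccc1)c1ccccc1 | intermediate
3 | (R)-citronellol, (3R)-3,7-dimethyloct-6-en-1-ol | C[C@H](CCC=C(C)C)CCO | starting material
4 | (R)-tert-butyl[(3,7-dimethyloct-6-en-1-yl)oxy]dimethylsilane | C[C@H](CCC=C(C)C)CCO[Si](C)(C)C(C)(C)C | intermediate
5 | ozonide, 3-[(R)-5-(tert-butyldimethylsilyloxy)-3-methylpentyl]-5,5-dimethyl-1,2,4-trioxolane (not isolated) | C[C@H](CCC1OOC(C)(C)O1)CCO[Si](C)(C)C(C)(C)C | intermediate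
6 | (R)-6-[(tert-butyldimethylsilyl)oxy]-4-methylhexanal | C[C@H](CCC=O)CCO[Si](C)(C)C(C)(C)C | intermediate
7 | ylide, triphenyl(5-phenylpentylidene)phosphorane (not isolated) | c1ccccc1CCCCC=P(c1ccccc1)(c1ccccc1)c1ccccc1 | intermediate
8 | (R,Z)-tert-butyldimethyl[(3-methyl-11-phenylundec-6-en-1-yl)oxy]silane | C[C@H](CC/C=C\CCCCc1ccccc1)CCO[Si](C)(C)C(C)(C)C | intermediate
9 | (R)-tert-butyldimethyl[(3-methyl-11-phenylundecyl)oxy]silane | C[C@H](CCCCCCCCc1ccccc1)CCO[Si](C)(C)C(C)(C)C | intermediate
10 | (R)-3-methyl-11-phenylundecan-1-ol | C[C@H](CCCCCCCCc1ccccc1)CCO | intermediate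
11 | (R)-3-methyl-11-phenylundecanal | C[C@H](CCCCCCCCc1ccccc1)CC=O | intermediate
12 | 1-(triphenylphosphoranylidene)propan-2-one | CC(=O)C=P(c1ccccc1)(c1ccccc1)c1ccccc1 | starting material
13 | (R,E)-6-methyl-14-phenyltetradec-3-en-2-one | C[C@H](CCCCCCCCc1ccccc1)C/C=C/C(C)=O | intermediate
14 | bromomagnesium enolate of 15 (not isolated) | C[C@H](CCCCCCCCc1ccccc1)C[C@H](C)C=C(C)O[Mg]Br | intermediate
15 | (4S,6R)-4,6-dimethyl-14-phenyltetradecan-2-one | C[C@H](CCCCCCCCc1ccccc1)C[C@H](C)CC(C)=O | intermediate
16 | (4S,6R)-2,4,6-trimethyl-14-phenyltetradec-1-ene | C[C@H](CCCCCCCCc1ccccc1)C[C@H](C)CC(C)=C | intermediate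
17 | carbonyl oxide of ketone 15 (not isolated) | C[C@H](CCCCCCCCc1ccccc1)C[C@H](C)CC(C)=[O+][O-] | intermediate
18 | (4S,6R)-2-hydroperoxy-2-methoxy-4,6-dimethyl-14-phenyltetradecane (both C2 epimers) | C[C@H](CCCCCCCCc1ccccc1)C[C@H](C)CC(C)(OC)OO | intermediate
19 | triethyl{[(4S,6R)-2-methoxy-4,6-dimethyl-14-phenyltetradecan-2-yl]peroxy}silane (both C2 epimers) | C[C@H](CCCCCCCCc1ccccc1)C[C@H](C)CC(C)(OC)OO[Si](CC)(CC)CC | intermediate
20 | 3-methylbut-3-en-1-ol | C=C(C)CCO | starting material
21 | tert-butyl[(3-methylbut-3-en-1-yl)oxy]diphenylsilane | C=C(C)CCO[Si](c1ccccc1)(c1ccccc1)C(C)(C)C | intermediate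
22 | peroxycarbenium ion from 19 (not isolated) | C[C@H](CCCCCCCCc1ccccc1)C[C@H](C)CC(C)=[O+]O[Si](CC)(CC)CC | intermediate
23 | tertiary carbocation after C4–C5 bond formation (both C5 epimers, not isolated) | C[C@H](CCCCCCCCc1ccccc1)C[C@H](C)CC(C)(OO[Si](CC)(CC)CC)C[C+](C)CCO[Si](c1ccccc1)(c1ccccc1)C(C)(C)C | intermediate
24 | tert-butyl{2-[(3S,5R)-5-[(2S,4R)-2,4-dimethyl-12-phenyldodecyl]-3,5-dimethyl-1,2-dioxolan-3-yl]ethoxy}diphenylsilane (cis-dimethyl; C3 carries the silyloxyethyl arm, C5 the chain) | C[C@H](CCCCCCCCc1ccccc1)C[C@H](C)C[C@]1(C)C[C@](C)(CCO[Si](c2ccccc2)(c2ccccc2)C(C)(C)C)OO1 | intermediate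
25 | 2-[(3S,5R)-5-[(2S,4R)-2,4-dimethyl-12-phenyldodecyl]-3,5-dimethyl-1,2-dioxolan-3-yl]ethan-1-ol | C[C@H](CCCCCCCCc1ccccc1)C[C@H](C)C[C@]1(C)C[C@](C)(CCO)OO1 | intermediate
26 | 2-[(3R,5R)-5-[(2S,4R)-2,4-dimethyl-12-phenyldodecyl]-3,5-dimethyl-1,2-dioxolan-3-yl]acetaldehyde (not isolated) | C[C@H](CCCCCCCCc1ccccc1)C[C@H](C)C[C@]1(C)C[C@](C)(CC=O)OO1 | intermediate
27 | 2-[(3R,5R)-5-[(2S,4R)-2,4-dimethyl-12-phenyldodecyl]-3,5-dimethyl-1,2-dioxolan-3-yl]acetic acid (CNP0188135.5) | C[C@H](CCCCCCCCc1ccccc1)C[C@H](C)C[C@]1(C)C[C@](C)(CC(=O)O)OO1 | target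

**Totals**

Total step count: 16.
Longest linear sequence: 14 steps, from (R)-citronellol 3 to 27 (steps 2–12 and 14–16).

**Steps most likely to fail**

1. Step 14. After the C4–C5 bond forms, proton loss from the tertiary cation or its capture by chloride may outrun closure by the peroxide oxygen. The peroxycarbenium ion beside the β-branched chain may also add so slowly that the Lewis acid oligomerises the alkene. Low cis and facial preference further dilutes the wanted isomer. Fallback: exchange the roles of the two partners, so that the functionalised four-carbon unit is the cation source and the plain hydrocarbon alkene is the nucleophile. The fallback sets out from 21 and from alkene 16. Ozonolysis of 21 in CH2Cl2/MeOH at −78 °C should give tert-butyl(3-hydroperoxy-3-methoxybutoxy)diphenylsilane F1. Silylation with Et3SiCl and imidazole gives tert-butyl{3-methoxy-3-[(triethylsilyl)peroxy]butoxy}diphenylsilane F2. SnCl4 in CH2Cl2 at −78 °C with 16 then forms C3–C4 first and closes O1–C5 on a cation that carries no heteroatom-bearing arm. The route is rejoined at 24 after the same separation of isomers.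

2. Step 9. Direct 1,2-addition of MeMgBr to the methyl ketone and uncatalysed background addition may erode both the yield and the facial selectivity at C4, leaving a C4 epimer that is hard to remove later. Fallback: change the acceptor class to an α,β-unsaturated thioester, which does not suffer 1,2-addition and is the most dependable substrate for copper/Josiphos methyl transfer. The fallback sets out from aldehyde 11. Wittig olefination with S-ethyl 2-(triphenylphosphoranylidene)ethanethioate gives S-ethyl (R,E)-5-methyl-13-phenyltridec-2-enethioate F3. MeMgBr with CuBr·SMe2 and the same Josiphos enantiomer in t-BuOMe at −75 °C gives S-ethyl (3S,5R)-3,5-dimethyl-13-phenyltridecanethioate F4. Fukuyama coupling with MeZnI and catalytic PdCl2(PPh3)2 converts the thioester into the methyl ketone, rejoining the route at 15.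

3. Step 11. The Criegee fragmentation may partly run the other way, returning ketone 15. Excess ozone may attack the phenyl ring. The hydroperoxy ketal may also lose hydrogen peroxide and revert to ketone on concentration. Fallback: bypass the alkene and ozone altogether. The fallback sets out from ketone 15. Ketalisation with HC(OMe)3 and catalytic TsOH in MeOH gives (4S,6R)-2,2-dimethoxy-4,6-dimethyl-14-phenyltetradecane F5. One methoxy group is then exchanged for hydroperoxy with anhydrous ethereal H2O2 and a trace of camphorsulfonic acid at 0 °C, stopped short of full conversion to limit the gem-dihydroperoxide. The route is rejoined at 18.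

**Further compounds**

F1 | step 14 | tert-butyl(3-hydroperoxy-3-methoxybutoxy)diphenylsilane | CC(OC)(OO)CCO[Si](c1ccccc1)(c1ccccc1)C(C)(C)C
F2 | step 14 | tert-butyl{3-methoxy-3-[(triethylsilyl)peroxy]butoxy}diphenylsilane | CC(OC)(OO[Si](CC)(CC)CC)CCO[Si](c1ccccc1)(c1ccccc1)C(C)(C)C
F3 | step 9 | S-ethyl (R,E)-5-methyl-13-phenyltridec-2-enethioate | C[C@H](CCCCCCCCc1ccccc1)C/C=C/C(=O)SCC
F4 | step 9 | S-ethyl (3S,5R)-3,5-dimethyl-13-phenyltridecanethioate | C[C@H](CCCCCCCCc1ccccc1)C[C@H](C)CC(=O)SCC
F5 | step 11 | (4S,6R)-2,2-dimethoxy-4,6-dimethyl-14-phenyltetradecane | C[C@H](CCCCCCCCc1ccccc1)C[C@H](C)CC(C)(OC)OC
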